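The carbocycle (ring C: C-4a, C-5, C-6, C-7, C-8, C-8a) is disconnected at C-5–C-6. The key step is a late single-atom exchange in this ring: a methoxide-catalysed rearrangement of an enol δ-lactone, in which oxygen bridges C-5 and C-7 and C-6 is an exocyclic isopropylidene carbon, moves C-6 into the ring and forms C-5–C-6. It exploits the non-enolisable β-diketone C-5(=O)–C-6(CH3)2–C-7(=O), the C-acyl isomer of an enol ester. The precursor, a spiro pyrano[4,3-b]pyran-5-one, comes from a domino Knoevenagel–hetero-Diels–Alder reaction of a keto lactone, isovaleraldehyde and (−)-β-pinene, whose bought stereocentres C-1′ and C-5′ are relayed to C-2 and C-4 in that one event.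

Key step: step 4

Remark: locants follow the chromene core of the target (O-1, spiro C-2, C-3, C-4, C-4a, C-5 to C-8, C-8a; pinane atoms primed) and are kept for the matching atoms of the precursors (in 11 the ring atom 6 is oxygen); keto lactone 7 is drawn as its diketo tautomer.

Step 1
Reactants: 1 2,2,4,4-tetramethylcyclobutane-1,3-dione; 2 tert-butyl acetate
Product: 5 tert-butyl 4,4,6-trimethyl-3,5-dioxoheptanoate, via lithium enolate of tert-butyl acetate 3 (not isolated), via lithium cyclobutanolate adduct 4 (not isolated)
Conditions: LiN(iPr)2 (1.1 equiv), THF, −78 °C; then 1, −78 → 0 °C; AcOH quench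
Reagents that add atoms: none
Why: Aldol addition of ester enolate 3 to one strained, non-enolisable carbonyl of 1 gives alkoxide 4, which opens by retro-aldol (retro-Claisen-type) C–C fragmentation with release of ring strain to the stabilised β-keto ester enolate, the same nucleophilic ring cleavage that this dione undergoes with alkoxides, amines and organometallic reagents; no stereocentre is formed.

Step 2
Reactants: 5 tert-butyl 4,4,6-trimethyl-3,5-dioxoheptanoate
Product: 7 5,5-dimethyl-6-(propan-2-ylidene)oxane-2,4-dione, via acylketene 6 (not isolated)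
Conditions: toluene (0.02 M), 110 °C, tert-butanol distilled off
Reagents that add atoms: none
Why: tert-Butyl β-keto esters lose tert-butanol on heating to give acylketenes, and the ketene carbon of 6 should be trapped in a six-membered closure by the oxygen of the δ-ketone, which can enolise only towards its isopropyl methine and so gives the exocyclic enol ether (acylketene route to pyran-2,4-diones); no stereocentre is formed.

Step 3
Reactants: 7 5,5-dimethyl-6-(propan-2-ylidene)oxane-2,4-dione; 8 isovaleraldehyde; 9 (−)-β-pinene
Product: 11 (2R,4R,1′R,5′S)-6′,6′,8,8-tetramethyl-4-(2-methylpropyl)-7-(propan-2-ylidene)-3,4,7,8-tetrahydro-5H-spiro[pyrano[4,3-b]pyran-2,2′-bicyclo[3.1.1]heptan]-5-one, via alkylidene keto lactone 10 (not isolated)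
Conditions: ethylenediammonium diacetate (10 mol%), 9 (5 equiv), toluene, 4 Å molecular sieves, 25 → 90 °C; chromatography
Reagents that add atoms: none
Why: Domino Knoevenagel–hetero-Diels–Alder reaction: the vinylogous acid 7 condenses with 8 to the locked s-cis 1-oxadiene 10, whose ketone oxygen and alkylidene carbon add with inverse electron demand across the exocyclic alkene of 9 (CH2 terminus to the alkylidene carbon, oxygen to the tertiary carbon), the gem-dimethyl bridge of 9 shielding one face so that oxygen enters anti to it and the spiro centre C-2 is set (2R) by the substrate, while C-4 follows from the endo/exo orientation, 4R arising when the bridgehead C-1′ lies under the oxadiene, so that the 4S epimer is expected as a co-product and is removed by chromatography.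

Step 4
Reactants: 11 (2R,4R,1′R,5′S)-6′,6′,8,8-tetramethyl-4-(2-methylpropyl)-7-(propan-2-ylidene)-3,4,7,8-tetrahydro-5H-spiro[pyrano[4,3-b]pyran-2,2′-bicyclo[3.1.1]heptan]-5-one
Product: 13 (2R,4R,1′R,5′S)-6,6,6′,6′,8,8-hexamethyl-4-(2-methylpropyl)-3,4-dihydrospiro[chromene-2,2′-bicyclo[3.1.1]heptane]-5,7(6H,8H)-dione, via sodium enolate 12 (not isolated)
Conditions: NaOMe (0.2 equiv), THF, 25 → 60 °C; aq. NH4Cl
Reagents that add atoms: none
Why: Methoxide adds to the lactone carbonyl C-5 of 11 and the enol oxygen O-6 leaves, which sets free, without strong base and at one site only, the tetrasubstituted sodium enolate 12 beside a methyl β-alkoxyacrylate; the enolate carbon C-6 then attacks the ester carbonyl C-5 and methoxide is expelled again, so that a catalytic chain replaces the ring oxygen by carbon. The closest known reaction type is the alkoxide-catalysed rearrangement of enol lactones to cyclic 1,3-diketones, an intramolecular Claisen (Dieckmann-type) acylation that is known for dimethylketene-derived isopropylidene enol δ-lactones, which give 2,2-dimethylcyclohexane-1,3-diones. Ring C closes in a 6-(enolexo)-exo-trig mode, the attacked C=O lying outside the new ring. No stereocentre is formed, and C-2, C-4, C-1′ and C-5′ are not at risk, since the only acidic C–H along the pathway is the isopropyl methine and the tertiary vinylogous-ester C–O bond at C-2 is as inert to base as a tert-alkyl ester. The step needs C- instead of O-acylation and must not run backwards: O-acylation only returns 11, whereas C-acylation trades an enol ester for two ketone carbonyls and is downhill, and in 13 the C-5 carbonyl is a deactivated vinylogous ester and C-7 lies between two quaternary carbons, so catalytic methoxide in an aprotic solvent should not cleave the product; the rearrangement has to follow step 3 because the free keto lactone 7 would be deprotonated at C-3 and so shielded from methoxide.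

Compound list
1 | 2,2,4,4-tetramethylcyclobutane-1,3-dione | CC1(C)C(=O)C(C)(C)C1=O | starting material
2 | tert-butyl acetate | CC(=O)OC(C)(C)C | starting material
3 | lithium enolate of tert-butyl acetate | [Li+].[O-]C(=C)OC(C)(C)C | intermediate
4 | lithium 1-(2-tert-butoxy-2-oxoethyl)-2,2,4,4-tetramethyl-3-oxocyclobutan-1-olate | [Li+].[O-]C1(CC(=O)OC(C)(C)C)C(C)(C)C(=O)C1(C)C | intermediate
5 | tert-butyl 4,4,6-trimethyl-3,5-dioxoheptanoate | CC(C)C(=O)C(C)(C)C(=O)CC(=O)OC(C)(C)C | intermediate
6 | 4,4,6-trimethylhept-1-ene-1,3,5-trione (acylketene) | CC(C)C(=O)C(C)(C)C(=O)C=C=O | intermediate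
7 | 5,5-dimethyl-6-(propan-2-ylidene)oxane-2,4-dione | CC(C)=C1OC(=O)CC(=O)C1(C)C | intermediate
8 | isovaleraldehyde (3-methylbutanal) | CC(C)CC=O | starting material
9 | (−)-β-pinene, (1S,5S)-6,6-dimethyl-2-methylidenebicyclo[3.1.1]heptane | C=C1CC[C@H]2C[C@@H]1C2(C)C | starting material
10 | (3Z)-5,5-dimethyl-3-(3-methylbutylidene)-6-(propan-2-ylidene)oxane-2,4-dione (reactive isomer of an equilibrating E/Z pair) | CC(C)C/C=C1\C(=O)OC(=C(C)C)C(C)(C)C1=O | intermediate
11 | (2R,4R,1′R,5′S)-6′,6′,8,8-tetramethyl-4-(2-methylpropyl)-7-(propan-2-ylidene)-3,4,7,8-tetrahydro-5H-spiro[pyrano[4,3-b]pyran-2,2′-bicyclo[3.1.1]heptan]-5-one | CC(C)C[C@@H]1C[C@@]2(CC[C@H]3C[C@@H]2C3(C)C)OC2=C1C(=O)OC(=C(C)C)C2(C)C | intermediate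
12 | sodium enolate of methyl (2R,4R,1′R,5′S)-6-(2,4-dimethyl-3-oxopentan-2-yl)-6′,6′-dimethyl-4-(2-methylpropyl)-3,4-dihydrospiro[pyran-2,2′-bicyclo[3.1.1]heptane]-5-carboxylate | [Na+].CC(C)C[C@@H]1C[C@@]2(CC[C@H]3C[C@@H]2C3(C)C)OC(C(C)(C)C([O-])=C(C)C)=C1C(=O)OC | intermediate
13 | (2R,4R,1′R,5′S)-6,6,6′,6′,8,8-hexamethyl-4-(2-methylpropyl)-3,4-dihydrospiro[chromene-2,2′-bicyclo[3.1.1]heptane]-5,7(6H,8H)-dione | CC(C)C[C@@H]1C[C@@]2(CC[C@H]3C[C@@H]2C3(C)C)OC2=C1C(=O)C(C)(C)C(=O)C2(C)C | target

Total step count: 4. Longest linear sequence: 4 steps (1 → 5 → 7 → 11 → 13).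

Steps most likely to fail

Step 3. The two lateral orientations of 9 under the oxadiene (endo/exo) may be poorly discriminated, which erodes the configuration at C-4. In addition, the Alder-ene reaction of 9, cycloaddition through the lactone carbonyl and 2:1 Michael adducts of 7 can divert material. Fallback: the cyclic oxadiene is replaced by an acyclic, chelating one under reagent control. Setting out from 1, methyl acetate and LiN(iPr)2 (in place of 2, as in step 1) should give methyl 4,4,6-trimethyl-3,5-dioxoheptanoate F1. Knoevenagel condensation with 8 (piperidine, AcOH, CH2Cl2, 0 °C) would give methyl 5-methyl-2-(2,2,4-trimethyl-3-oxopentanoyl)hex-2-enoate F2, in which only the ketone can be the oxadiene terminus. Two-point binding of its 1,3-dicarbonyl unit to a chiral divalent-copper Lewis acid (Cu(OTf)2 with a 2,2′-isopropylidenebis(4-tert-butyl-2-oxazoline) ligand, 10 mol%, CH2Cl2, −40 → 0 °C) leaves one oxadiene face open; the ligand antipode is chosen so that this face forces C-1′ of 9 under the diene. The cycloaddition should then give methyl (2R,4R,1′R,5′S)-6-(2,4-dimethyl-3-oxopentan-2-yl)-6′,6′-dimethyl-4-(2-methylpropyl)-3,4-dihydrospiro[pyran-2,2′-bicyclo[3.1.1]heptane]-5-carboxylate F3. LiN(iPr)2 (1.2 equiv, THF, −78 → 25 °C) would close C-5–C-6 by Dieckmann-type acylation, and the sequence comes back to the route at 13.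

Step 4. The acyl transfer may stall at the ring-opened stage, for example by protonation of the hindered enolate, so that the chain does not turn over, or the Claisen equilibrium may drain back through alkoxide attack. Fallback: the catalytic equilibrium isomerisation is replaced by a stoichiometric, kinetically controlled acylation with a better acyl donor. Setting out from 11, EtSH (5 equiv), Et3N and catalytic DMAP in CH2Cl2 should open the enol ester to S-ethyl (2R,4R,1′R,5′S)-6-(2,4-dimethyl-3-oxopentan-2-yl)-6′,6′-dimethyl-4-(2-methylpropyl)-3,4-dihydrospiro[pyran-2,2′-bicyclo[3.1.1]heptane]-5-carbothioate F4. LiN(iPr)2 (1.2 equiv, THF, −78 → 0 °C) would then form the isopropyl ketone enolate irreversibly, and this acylates on carbon at the thioester. The thiolate that leaves is too weak a nucleophile to cleave the hindered diketone, and the sequence comes back to the route at 13.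

Step 2. Bimolecular consumption of the acylketene (dimerisation, re-addition of tert-butanol) may outrun the intramolecular O-acylation by a hindered, barely enolised ketone. Fallback: the thermal ketene route is replaced by acid-mediated enol lactonisation through a mixed anhydride. Setting out from 5, CF3CO2H (CH2Cl2, 0 °C) would remove the tert-butyl group to give 4,4,6-trimethyl-3,5-dioxoheptanoic acid F5. (CF3CO)2O would convert this into the mixed anhydride 4,4,6-trimethyl-3,5-dioxoheptanoic trifluoroacetic anhydride F6, which the ketone oxygen attacks in the same six-membered closure at 0 → 25 °C. The sequence comes back to the route at 7.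

Further compounds
F1 | step 3 | methyl 4,4,6-trimethyl-3,5-dioxoheptanoate | CC(C)C(=O)C(C)(C)C(=O)CC(=O)OC
F2 | step 3 | methyl (2Z)-5-methyl-2-(2,2,4-trimethyl-3-oxopentanoyl)hex-2-enoate (reactive isomer of an E/Z pair) | CC(C)C/C=C(\C(=O)OC)C(=O)C(C)(C)C(=O)C(C)C
F3 | step 3 | methyl (2R,4R,1′R,5′S)-6-(2,4-dimethyl-3-oxopentan-2-yl)-6′,6′-dimethyl-4-(2-methylpropyl)-3,4-dihydrospiro[pyran-2,2′-bicyclo[3.1.1]heptane]-5-carboxylate | CC(C)C[C@@H]1C[C@@]2(CC[C@H]3C[C@@H]2C3(C)C)OC(C(C)(C)C(=O)C(C)C)=C1C(=O)OC
F4 | step 4 | S-ethyl (2R,4R,1′R,5′S)-6-(2,4-dimethyl-3-oxopentan-2-yl)-6′,6′-dimethyl-4-(2-methylpropyl)-3,4-dihydrospiro[pyran-2,2′-bicyclo[3.1.1]heptane]-5-carbothioate | CC(C)C[C@@H]1C[C@@]2(CC[C@H]3C[C@@H]2C3(C)C)OC(C(C)(C)C(=O)C(C)C)=C1C(=O)SCC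
F5 | step 2 | 4,4,6-trimethyl-3,5-dioxoheptanoic acid | CC(C)C(=O)C(C)(C)C(=O)CC(=O)O
F6 | step 2 | 4,4,6-trimethyl-3,5-dioxoheptanoic trifluoroacetic anhydride | CC(C)C(=O)C(C)(C)C(=O)CC(=O)OC(=O)C(F)(F)F
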